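**Strategy.** Everything rests on closing ring C through the aryl ether bond O1–C8a, made in the same operation as C4–C4a on the neighboring carbon of ring A. Fluoride frees the C2 alkoxide of an acyclic, enantiopure β-silyloxy amide (ring B, C2, C3, C4) and an aryne from a silylaryl triflate (ring A). The oxygen adds to the aryne at C8a and the aryl anion at C4a closes ring C on the amide. The step exploits the C5 oxygen next to C4a, which steers the alkoxide to C8a, and the ortho relation of O1 and the C4 carbonyl. C2 is set beforehand by a catalytic Mukaiyama aldol on the geranylated ring B aldehyde.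

Key step: step 10

Remark 1: atoms are numbered as in flavanone (O1, C2, C3, C4, C4a, C5–C8, C8a for rings C and A; primed numbers for ring B).
Remark 2: in step 3 the ligand antipode must expose the Si face of the formyl group of 6. The (S)-binaphthyl ligand is written on the assumption that it does so; otherwise its mirror image is used.

**Ring B fragment (steps 1–4)**

Step 1
Reactants: 1 2-bromo-3-hydroxy-4-methoxybenzaldehyde
Product: 2 2-bromo-4-methoxy-3-(methoxymethoxy)benzaldehyde
Conditions: MOMCl, i-Pr2NEt, CH2Cl2, 0 °C to rt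
Reagents that add atoms: chloromethyl methyl ether COCCl
Why: Williamson-type O-alkylation of the phenol; the MOM acetal withstands the organolithium, fluoride and aryne steps and leaves under mild acid at the end.

Step 2
Reactants: 2 2-bromo-4-methoxy-3-(methoxymethoxy)benzaldehyde; 3 geranyl bromide, (2E)-1-bromo-3,7-dimethylocta-2,6-diene
Product: 6 2-[(2E)-3,7-dimethylocta-2,6-dien-1-yl]-4-methoxy-3-(methoxymethoxy)benzaldehyde, via lithium amino alkoxide 4 (not isolated), via aryllithium 5 (not isolated)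
Conditions: LiN(Me)CH2CH2NMe2 (from the amine and n-BuLi), THF, −20 °C; n-BuLi, −78 °C; CuBr·SMe2, −78 to −40 °C; 3, to 0 °C; aq NH4Cl
Reagents that add atoms: none
Why: The aldehyde is masked in situ as a lithium α-amino alkoxide, Br–Li exchange and transmetalation to copper give an aryl nucleophile that displaces the primary allylic bromide of 3 in SN2 fashion with retention of the (E)-olefin, and aqueous work-up returns the aldehyde.

Step 3
Reactants: 6 2-[(2E)-3,7-dimethylocta-2,6-dien-1-yl]-4-methoxy-3-(methoxymethoxy)benzaldehyde; 7 1-methoxy-1-(trimethylsilyloxy)ethene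
Product: 8 methyl (3S)-3-{2-[(2E)-3,7-dimethylocta-2,6-dien-1-yl]-4-methoxy-3-(methoxymethoxy)phenyl}-3-[(trimethylsilyl)oxy]propanoate
Conditions: Ti(OiPr)4 (5 mol %), (S)-2-[(3-bromo-5-tert-butyl-2-hydroxybenzylidene)amino]-2'-hydroxy-1,1'-binaphthyl (5 mol %), 3,5-di-tert-butylsalicylic acid (5 mol %), Et2O, −10 °C; filtration through Et3N-washed silica
Reagents that add atoms: none
Why: Catalytic enantioselective Mukaiyama aldol addition with silyl transfer; the chiral titanium Schiff base complex directs the ketene acetal to the Si face of the formyl group, which sets C2 as (S) under catalyst control and delivers the alcohol already as its TMS ether.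

Step 4
Reactants: 8 methyl (3S)-3-{2-[(2E)-3,7-dimethylocta-2,6-dien-1-yl]-4-methoxy-3-(methoxymethoxy)phenyl}-3-[(trimethylsilyl)oxy]propanoate
Product: 9 (3S)-3-{2-[(2E)-3,7-dimethylocta-2,6-dien-1-yl]-4-methoxy-3-(methoxymethoxy)phenyl}-1-(morpholin-4-yl)-3-[(trimethylsilyl)oxy]propan-1-one
Conditions: morpholine, i-PrMgCl, THF, −20 to 0 °C; pH 7 phosphate buffer
Reagents that add atoms: morpholine C1COCCN1
Why: Aminolysis of the methyl ester by the magnesium amide of morpholine at low temperature; the silyl ether and the benzylic stereocenter, which carries no acidic hydrogen, should be left untouched, and the tertiary amide is the acyl acceptor needed in step 10.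

**Ring A fragment (steps 5–9)**

Step 5
Reactants: 10 5-methoxybenzene-1,3-diol
Product: 11 1-methoxy-3,5-bis(methoxymethoxy)benzene
Conditions: MOMCl (2.5 equiv), i-Pr2NEt, CH2Cl2, 0 °C to rt
Reagents that add atoms: chloromethyl methyl ether COCCl
Why: Double O-alkylation of the resorcinol; the two MOM ethers are the ortho-directing groups for step 6.

Step 6
Reactants: 11 1-methoxy-3,5-bis(methoxymethoxy)benzene
Product: 13 2-bromo-5-methoxy-1,3-bis(methoxymethoxy)benzene, via aryllithium 12 (not isolated)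
Conditions: n-BuLi, TMEDA, THF, 0 °C; BrCH2CH2Br, −78 °C to rt
Reagents that add atoms: 1,2-dibromoethane BrCCBr
Why: Directed ortho-metalation at the carbon flanked by both MOM ethers (cooperative coordination; the other two ring C–H bonds have only one MOM neighbor), followed by bromine transfer from 1,2-dibromoethane.

Step 7
Reactants: 13 2-bromo-5-methoxy-1,3-bis(methoxymethoxy)benzene
Product: 14 2-bromo-5-methoxybenzene-1,3-diol
Conditions: HCl (cat.), MeOH, 50 °C
Reagents that add atoms: none
Why: Acid-catalyzed acetal exchange with methanol removes both MOM groups; the aryl bromide is inert.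

Step 8
Reactants: 14 2-bromo-5-methoxybenzene-1,3-diol
Product: 18 3-hydroxy-5-methoxy-2-(trimethylsilyl)phenyl trifluoromethanesulfonate, via bis(silyl) ether 15 (not isolated), via lithium phenoxide 16 (not isolated), via silyloxy triflate 17 (not isolated)
Conditions: (Me3Si)2NH, THF, reflux, then evaporation; n-BuLi, THF, −100 to −78 °C; Tf2O, −100 °C to rt; pH 7 buffer, then MeOH, rt
Reagents that add atoms: hexamethyldisilazane C[Si](C)(C)N[Si](C)(C)C; trifluoromethanesulfonic anhydride O=S(=O)(OS(=O)(=O)C(F)(F)F)C(F)(F)F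
Why: O-silylation, Br–Li exchange and anionic 1,3 O-to-C silyl migration (retro-Brook rearrangement) put silicon on carbon and desymmetrize the ring; the phenoxide released is triflated and the remaining labile aryl silyl ether is hydrolyzed on work-up.

Step 9
Reactants: 18 3-hydroxy-5-methoxy-2-(trimethylsilyl)phenyl trifluoromethanesulfonate
Product: 19 5-methoxy-3-(methoxymethoxy)-2-(trimethylsilyl)phenyl trifluoromethanesulfonate
Conditions: MOMCl, i-Pr2NEt, CH2Cl2, −20 to 0 °C
Reagents that add atoms: chloromethyl methyl ether COCCl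
Why: O-alkylation of the phenol with MOMCl under a weak amine base at low temperature, which should outrun base-induced C-to-O silyl migration.

**Union and end game (steps 10–11)**

Step 10
Reactants: 9 (3S)-3-{2-[(2E)-3,7-dimethylocta-2,6-dien-1-yl]-4-methoxy-3-(methoxymethoxy)phenyl}-1-(morpholin-4-yl)-3-[(trimethylsilyl)oxy]propan-1-one; 19 5-methoxy-3-(methoxymethoxy)-2-(trimethylsilyl)phenyl trifluoromethanesulfonate (1.2 equiv)
Product: 22 (2S)-2-{2-[(2E)-3,7-dimethylocta-2,6-dien-1-yl]-4-methoxy-3-(methoxymethoxy)phenyl}-7-methoxy-5-(methoxymethoxy)-2,3-dihydro-4H-chromen-4-one, via aryne 20 (not isolated), via cesium hemiaminal alkoxide 21 (not isolated)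
Conditions: CsF (3 equiv), 18-crown-6, THF, 0 °C to rt; then aq citric acid (pH 4–5), 0 °C
Reagents that add atoms: none
Why: Proposed new method: fluoride cleaves the O–Si bond of 9 and the C–Si bond of 19, so a cesium alkoxide and aryne 20 meet in the flask; the alkoxide oxygen adds to the aryne carbon remote from the OMOM group (O1–C8a), and the aryl anion left at C4a, flanked by two oxygens, attacks the tethered morpholine amide (C4a–C4) to give hemiaminal alkoxide 21, which releases the ketone only on acidic work-up. The closest known reaction type is the fluoride-induced annulation of arynes with salicylates to xanthones and the aryne insertion into the N–CO bond of β-lactams (nucleophilic addition to the aryne, then intramolecular acyl capture); an aliphatic alkoxide released from a silyl ether has not been used in this way. Ring C is closed by a formal [4+2] annulation (O1, C2, C3, C4 onto C8a, C4a), whose last event is a 6-exo-trig attack of the aryl anion on the amide carbonyl. No stereocenter is formed: C2 comes from 9 and is not touched, because the amide alkoxide has no ready retro-aldol path and no enolizable flavanone exists in the basic medium before the quench. The step needs O-attack at C8a, secured by the distortion of the 3-alkoxyaryne by the C5 OMOM group, and capture of the aryl anion by the amide before protonation, secured by the proton-free release of the alkoxide from the silyl ether.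

Step 11
Reactants: 22 (2S)-2-{2-[(2E)-3,7-dimethylocta-2,6-dien-1-yl]-4-methoxy-3-(methoxymethoxy)phenyl}-7-methoxy-5-(methoxymethoxy)-2,3-dihydro-4H-chromen-4-one
Product: 23 (2S)-2-{2-[(2E)-3,7-dimethylocta-2,6-dien-1-yl]-3-hydroxy-4-methoxyphenyl}-5-hydroxy-7-methoxy-2,3-dihydro-4H-chromen-4-one (CNP0130331.1)
Conditions: HCl (1 M, from AcCl in MeOH), MeOH/THF, 0 °C to rt
Reagents that add atoms: none
Why: Acid-catalyzed transfer of both MOM acetals to methanol (the C5 acetal assisted by the peri carbonyl); dilute acid at room temperature should avoid cyclization of the geranyl olefin onto the C3' phenol, and the flavanone C2 center is configurationally stable in acid.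

**Compound list**

1 | 2-bromo-3-hydroxy-4-methoxybenzaldehyde | O=Cc1ccc(OC)c(O)c1Br | starting material
2 | 2-bromo-4-methoxy-3-(methoxymethoxy)benzaldehyde | O=Cc1ccc(OC)c(OCOC)c1Br | intermediate
3 | (2E)-1-bromo-3,7-dimethylocta-2,6-diene (geranyl bromide) | BrC/C=C(\C)CCC=C(C)C | starting material
4 | lithium [2-bromo-4-methoxy-3-(methoxymethoxy)phenyl]{[2-(dimethylamino)ethyl](methyl)amino}methanolate (not isolated) | [Li]OC(N(C)CCN(C)C)c1ccc(OC)c(OCOC)c1Br | intermediate
5 | aryllithium from 4 by Br–Li exchange (not isolated) | [Li]OC(N(C)CCN(C)C)c1ccc(OC)c(OCOC)c1[Li] | intermediate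
6 | 2-[(2E)-3,7-dimethylocta-2,6-dien-1-yl]-4-methoxy-3-(methoxymethoxy)benzaldehyde | O=Cc1ccc(OC)c(OCOC)c1C/C=C(\C)CCC=C(C)C | intermediate
7 | 1-methoxy-1-(trimethylsilyloxy)ethene | C=C(OC)O[Si](C)(C)C | starting material
8 | methyl (3S)-3-{2-[(2E)-3,7-dimethylocta-2,6-dien-1-yl]-4-methoxy-3-(methoxymethoxy)phenyl}-3-[(trimethylsilyl)oxy]propanoate | C[Si](C)(C)O[C@H](c1ccc(OC)c(OCOC)c1C/C=C(\C)CCC=C(C)C)CC(=O)OC | intermediate
9 | (3S)-3-{2-[(2E)-3,7-dimethylocta-2,6-dien-1-yl]-4-methoxy-3-(methoxymethoxy)phenyl}-1-(morpholin-4-yl)-3-[(trimethylsilyl)oxy]propan-1-one | C[Si](C)(C)O[C@H](c1ccc(OC)c(OCOC)c1C/C=C(\C)CCC=C(C)C)CC(=O)N1CCOCC1 | intermediate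
10 | 5-methoxybenzene-1,3-diol | COc1cc(O)cc(O)c1 | starting material
11 | 1-methoxy-3,5-bis(methoxymethoxy)benzene | COCOc1cc(OC)cc(OCOC)c1 | intermediate
12 | [4-methoxy-2,6-bis(methoxymethoxy)phenyl]lithium (not isolated) | [Li]c1c(OCOC)cc(OC)cc1OCOC | intermediate
13 | 2-bromo-5-methoxy-1,3-bis(methoxymethoxy)benzene | COCOc1cc(OC)cc(OCOC)c1Br | intermediate
14 | 2-bromo-5-methoxybenzene-1,3-diol | COc1cc(O)c(Br)c(O)c1 | intermediate
15 | 2-bromo-5-methoxy-1,3-bis[(trimethylsilyl)oxy]benzene (not isolated) | COc1cc(O[Si](C)(C)C)c(Br)c(O[Si](C)(C)C)c1 | intermediate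
16 | lithium 5-methoxy-2-(trimethylsilyl)-3-[(trimethylsilyl)oxy]phenolate (not isolated) | COc1cc(O[Li])c([Si](C)(C)C)c(O[Si](C)(C)C)c1 | intermediate
17 | 5-methoxy-2-(trimethylsilyl)-3-[(trimethylsilyl)oxy]phenyl trifluoromethanesulfonate (not isolated) | COc1cc(O[Si](C)(C)C)c([Si](C)(C)C)c(OS(=O)(=O)C(F)(F)F)c1 | intermediate
18 | 3-hydroxy-5-methoxy-2-(trimethylsilyl)phenyl trifluoromethanesulfonate | COc1cc(O)c([Si](C)(C)C)c(OS(=O)(=O)C(F)(F)F)c1 | intermediate
19 | 5-methoxy-3-(methoxymethoxy)-2-(trimethylsilyl)phenyl trifluoromethanesulfonate | COCOc1cc(OC)cc(OS(=O)(=O)C(F)(F)F)c1[Si](C)(C)C | intermediate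
20 | 5-methoxy-3-(methoxymethoxy)benzyne (1,2-didehydrobenzene; not isolated) | COCOC1=CC(OC)=CC#C1 | intermediate
21 | cesium (2S)-2-{2-[(2E)-3,7-dimethylocta-2,6-dien-1-yl]-4-methoxy-3-(methoxymethoxy)phenyl}-7-methoxy-5-(methoxymethoxy)-4-(morpholin-4-yl)-3,4-dihydro-2H-chromen-4-olate (C4 epimers; not isolated) | COc1cc(OCOC)c2c(c1)O[C@H](c1ccc(OC)c(OCOC)c1C/C=C(\C)CCC=C(C)C)CC2([O-])N1CCOCC1.[Cs+] | intermediate
22 | (2S)-2-{2-[(2E)-3,7-dimethylocta-2,6-dien-1-yl]-4-methoxy-3-(methoxymethoxy)phenyl}-7-methoxy-5-(methoxymethoxy)-2,3-dihydro-4H-chromen-4-one | COc1cc(OCOC)c2c(c1)O[C@H](c1ccc(OC)c(OCOC)c1C/C=C(\C)CCC=C(C)C)CC2=O | intermediate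
23 | (2S)-2-{2-[(2E)-3,7-dimethylocta-2,6-dien-1-yl]-3-hydroxy-4-methoxyphenyl}-5-hydroxy-7-methoxy-2,3-dihydro-4H-chromen-4-one | COc1cc(O)c2c(c1)O[C@H](c1ccc(OC)c(O)c1C/C=C(\C)CCC=C(C)C)CC2=O | target

**Step count and risks**

Total step count: 11. Longest linear sequence: 7 steps (steps 5 to 11); the other branch runs through 6 steps (1 to 4, 10, 11).

Steps most likely to fail:

1. Step 10 (Proposed new method). What may go wrong: the aryl anion is protonated, or takes a proton from C3, before it reaches the amide, so that an uncyclized aryl ether or an elimination product forms; the aryne undergoes ene reaction with the geranyl olefins; fluoride competes with the alkoxide for the aryne. Fallback (known chemistry; the same O1–C8a bond closes ring C by intramolecular Ullmann etherification): it sets out from 6 and comes back at 22. Commercial 1-bromo-3,5-dimethoxybenzene is acetylated (AcCl, AlCl3, CH2Cl2, 0 °C; Friedel–Crafts acylation para to one methoxy group and ortho to bromine) to 1-(2-bromo-4,6-dimethoxyphenyl)ethanone F1. BCl3 (CH2Cl2, −78 to 0 °C) cleaves only the methoxy group chelated to the carbonyl and gives 1-(2-bromo-6-hydroxy-4-methoxyphenyl)ethanone F2, which is capped (MOMCl, i-Pr2NEt) as 1-[2-bromo-4-methoxy-6-(methoxymethoxy)phenyl]ethanone F3 and converted (LDA, TMSCl, THF, −78 °C) into its silyl enol ether {1-[2-bromo-4-methoxy-6-(methoxymethoxy)phenyl]ethenyl}oxy(trimethyl)silane F4. A Mukaiyama aldol addition of F4 to 6 under a tartrate-derived chiral (acyloxy)borane (antipode chosen for Si-face addition; EtCN, −78 °C; acidic work-up) should give the (3S)-β-hydroxy ketone F5. NaBH4 should then give the 1,3-diol F6. CuI/3,4,7,8-tetramethyl-1,10-phenanthroline/Cs2CO3 in toluene at 110 °C should close O1–C8a to the flavan-4-ol F7; only the C2 hydroxyl can reach the C–Br carbon through a six-membered ring, and with no ketone present neither retro-aldol cleavage nor ring opening can erode C2. Oxidation of the C4 alcohol with DMP (1,1,1-triacetoxy-1,1-dihydro-1,2-benziodoxol-3(1H)-one) returns 22.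

2. Step 3. What may go wrong: poor facial selectivity or slow turnover with the ortho-substituted, electron-rich aldehyde, and loss of the TMS ether on isolation. Fallback: it sets out from 6 and comes back at 8. Aldol addition of methyl acetate (LDA, THF, −78 °C) gives racemic methyl 3-{2-[(2E)-3,7-dimethylocta-2,6-dien-1-yl]-4-methoxy-3-(methoxymethoxy)phenyl}-3-hydroxypropanoate F8. Oxidation with DMP gives the β-keto ester F9. Asymmetric transfer hydrogenation with RuCl(p-cymene)[(S,S)-TsDPEN] in HCO2H/Et3N should give the (3S)-hydroxy ester F10, with hydride delivered as in the reduction of acetophenone to (S)-1-phenylethanol and the olefins left alone. TMSCl/imidazole then gives 8.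

3. Step 2. What may go wrong: incomplete masking of the aldehyde so that n-BuLi adds to it, protonation of the aryl metal before coupling, or SN2' attack on the allylic bromide. Fallback: it sets out from 2 and comes back at 6. The aldehyde is protected as an isolated acetal, 2-[2-bromo-4-methoxy-3-(methoxymethoxy)phenyl]-1,3-dioxolane F11 (1,2-bis(trimethylsilyloxy)ethane, TMSOTf cat., CH2Cl2, −78 °C). Br–Li exchange (n-BuLi, THF, −78 °C) gives [6-(1,3-dioxolan-2-yl)-3-methoxy-2-(methoxymethoxy)phenyl]lithium F12, which after transmetalation with CuBr·SMe2 is alkylated by 3 to 2-{2-[(2E)-3,7-dimethylocta-2,6-dien-1-yl]-4-methoxy-3-(methoxymethoxy)phenyl}-1,3-dioxolane F13. PPTS in wet acetone releases 6.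

Further compounds
F1 | step 10 | 1-(2-bromo-4,6-dimethoxyphenyl)ethanone | CC(=O)c1c(Br)cc(OC)cc1OC
F2 | step 10 | 1-(2-bromo-6-hydroxy-4-methoxyphenyl)ethanone | CC(=O)c1c(O)cc(OC)cc1Br
F3 | step 10 | 1-[2-bromo-4-methoxy-6-(methoxymethoxy)phenyl]ethanone | CC(=O)c1c(OCOC)cc(OC)cc1Br
F4 | step 10 | {1-[2-bromo-4-methoxy-6-(methoxymethoxy)phenyl]ethenyl}oxy(trimethyl)silane | C=C(O[Si](C)(C)C)c1c(OCOC)cc(OC)cc1Br
F5 | step 10 | (3S)-1-[2-bromo-4-methoxy-6-(methoxymethoxy)phenyl]-3-{2-[(2E)-3,7-dimethylocta-2,6-dien-1-yl]-4-methoxy-3-(methoxymethoxy)phenyl}-3-hydroxypropan-1-one | O[C@H](c1ccc(OC)c(OCOC)c1C/C=C(\C)CCC=C(C)C)CC(=O)c1c(OCOC)cc(OC)cc1Br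
F6 | step 10 | (3S)-1-[2-bromo-4-methoxy-6-(methoxymethoxy)phenyl]-3-{2-[(2E)-3,7-dimethylocta-2,6-dien-1-yl]-4-methoxy-3-(methoxymethoxy)phenyl}propane-1,3-diol (C1 epimers) | O[C@H](c1ccc(OC)c(OCOC)c1C/C=C(\C)CCC=C(C)C)CC(O)c1c(OCOC)cc(OC)cc1Br
F7 | step 10 | (2S)-2-{2-[(2E)-3,7-dimethylocta-2,6-dien-1-yl]-4-methoxy-3-(methoxymethoxy)phenyl}-7-methoxy-5-(methoxymethoxy)-3,4-dihydro-2H-chromen-4-ol (C4 epimers) | COc1cc(OCOC)c2c(c1)O[C@H](c1ccc(OC)c(OCOC)c1C/C=C(\C)CCC=C(C)C)CC2O
F8 | step 3 | methyl 3-{2-[(2E)-3,7-dimethylocta-2,6-dien-1-yl]-4-methoxy-3-(methoxymethoxy)phenyl}-3-hydroxypropanoate (racemic) | OC(c1ccc(OC)c(OCOC)c1C/C=C(\C)CCC=C(C)C)CC(=O)OC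
F9 | step 3 | methyl 3-{2-[(2E)-3,7-dimethylocta-2,6-dien-1-yl]-4-methoxy-3-(methoxymethoxy)phenyl}-3-oxopropanoate | O=C(c1ccc(OC)c(OCOC)c1C/C=C(\C)CCC=C(C)C)CC(=O)OC
F10 | step 3 | methyl (3S)-3-{2-[(2E)-3,7-dimethylocta-2,6-dien-1-yl]-4-methoxy-3-(methoxymethoxy)phenyl}-3-hydroxypropanoate | O[C@H](c1ccc(OC)c(OCOC)c1C/C=C(\C)CCC=C(C)C)CC(=O)OC
F11 | step 2 | 2-[2-bromo-4-methoxy-3-(methoxymethoxy)phenyl]-1,3-dioxolane | COCOc1c(OC)ccc(C2OCCO2)c1Br
F12 | step 2 | [6-(1,3-dioxolan-2-yl)-3-methoxy-2-(methoxymethoxy)phenyl]lithium | COCOc1c(OC)ccc(C2OCCO2)c1[Li]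
F13 | step 2 | 2-{2-[(2E)-3,7-dimethylocta-2,6-dien-1-yl]-4-methoxy-3-(methoxymethoxy)phenyl}-1,3-dioxolane | COCOc1c(OC)ccc(C2OCCO2)c1C/C=C(\C)CCC=C(C)C
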